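Start from the clock: cedar, ash and larch are read at 4.0 min, and they differ in the partner charged.

all flasks: substrate 0.050 M

|  | partner | capture agent | remark | time |
|---|---|---|---|---|
| eta | 0.028 M | 1 mM | run made earlier |  |
| zeta | 0.12 M | 1 mM | run made earlier |  |
| cedar | 0.0480 M | 1.00 mM |  | 4.0 min |
| ash | 0.0950 M | 1.00 mM |  | 4.0 min |
| larch | 0.190 M | 1.00 mM |  | 4.0 min |

| run | time / min | open intermediate / % | target / % | substrate / % | side product / % |
|---|---|---|---|---|---|
| eta | 0.333 | 5 | 0 | 93 | 1 |
| eta | 0.667 | 11 | 0 | 89 | 1 |
| eta | 1.00 | 16 | 0 | 86 | 5 |
| eta | 2.00 | 23 | 0 | 65 | 3 |
| eta | 4.00 | 23 | 13 | 53 | 10 |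
| zeta | 0.333 | 7 | 0 | 93 | 0 |
| zeta | 1.00 | 15 | 7 | 76 | 12 |
| zeta | 2.00 | 17 | 10 | 58 | 17 |
| zeta | 3.00 | 12 | 16 | 42 | 23 |
| zeta | 4.00 | 16 | 23 | 33 | 28 |

(standard deviation of a reading: 2 percentage points)



- which of these there is most of at the end, counted by the substrate in it, cedar (substrate / side product / open intermediate / target)
- which of these there is most of at the end, counted by the substrate in it, ash (substrate / side product / open intermediate / target)
- which of these there is most of at the end, counted by the substrate in it, larch (substrate / side product / open intermediate / target)
- final amount of the leader among these, as a percentage of the substrate charged, in cedar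
- final amount of the leader among these, as a percentage of the substrate charged, in ash
- final amount of the leader among these, as a percentage of the substrate charged, in larch

Freeze [partner] at its charge and treat the loss of substrate as pseudo-first-order, with an apparent constant k read from the last reading of a run. Eta gives 0.159 min⁻¹ and zeta gives 0.277 min⁻¹. So k climbs by 1.29 M⁻¹ min⁻¹ along [partner], from 0.123 min⁻¹ when the line is carried back to no partner. On this line k is 0.184 min⁻¹ in cedar, 0.245 min⁻¹ in ash and 0.367 min⁻¹ in larch. That reckons substrate at 47.8 %, 37.5 % and 23.0 %, in the same order.

Next, my first guess gives side product the partner-dependent share of the lost substrate. The link is weak: on zeta that share makes 37.3 %, more than the 28 % read, a gap of 9.3 percentage points where a reading scatters by 2 points.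

So reforge it. Integrated substrate is the lost fraction over k, 2.42 min on zeta. Dividing zeta's side product by that and by [partner] as charged gives 0.965 M⁻¹ min⁻¹, the side constant: side product made per unit of charged [partner] and of integrated substrate. Put back on eta, it gives 8.00 % against 10 % read.

Side product then comes to 13.1 % in cedar, 23.4 % in ash and 38.4 % in larch. Target and open intermediate ended no higher than 23 % in eta and zeta. So I commit to substrate leading in cedar and ash, and to side product leading in larch, where my figure for it stands above my figure for substrate.

The forecast names substrate at 46 % (41 % to 51 %) for cedar, substrate at 38 % (33 % to 43 %) for ash, and side product at 41 % (33 % to 49 %) for larch. Its leaders are mine; its figure for larch stands 2.6 points above my side product there. Its ground: “Side-product yields over the integrated substrate give that same second-order constant in both runs.”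

The flasks give substrate at 45.6 % in cedar, substrate at 36.8 % in ash and side product at 41.4 % in larch, each inside the forecast's range. The side constant is reckoned on partner as charged, but in ash free partner stands at 0 % of its charge at 4.00 min, and the second intermediate stands at 0.0724 M, less than the 0.0950 M of partner charged. The side constant of 0.965 M⁻¹ min⁻¹ gave 23.4 % of side product for ash, and the flask holds 24.0 %.

    open intermediate + capture agent → trapped intermediate (k = 0.230 M⁻¹ s⁻¹)
    open intermediate + second intermediate → target (k = 0.0840 M⁻¹ s⁻¹)
    substrate + second intermediate → side product (k = 0.0210 M⁻¹ s⁻¹)
    2 open intermediate → homo product (k = 0.0560 M⁻¹ s⁻¹)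
    partner → second intermediate (k = 0.0620 s⁻¹)
    substrate ⇌ open intermediate (K = 1.60, k = 0.00300 s⁻¹)

The forecast's leader for ash gives way in a neighbour of ash charged with 0.24 M of partner. On the line k there is 0.432 min⁻¹, which reckons substrate at 17.8 %, and the side constant gives 44.1 % of side product. The computed flask holds 18.9 % of substrate and 48.4 % of side product, so side product leads.

The numbers in the tables were computed with constants of no real substance.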